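All compound numbers below refer to the numbered route and the compound list that follows it.

## The problem

Target 19 is an achiral flavone. Ring C is a 4-pyranone fused through C4a–C8a to benzene ring A and carries aryl ring B at C2. With no stereocentre, the task is one of regiochemistry and of the timing of functional groups. Ring A is hexasubstituted: C5, C6, C7 and C8 bear OH, OMe, OH and OMe in turn, so four adjacent oxygens must be installed and told apart, which stepwise substitution of a benzene ring does poorly. Ring B holds a catechol (3'-OH, 4'-OH) beside 5'-OMe; with the electron-rich ring A this makes the free polyphenol sensitive to base and air, so the phenols should be unmasked last and under neutral conditions. The 5-OH is held in a hydrogen bond to the C4 carbonyl and is far less nucleophilic than the other phenols, which allows O8 to be methylated beside it. The enabling feature is that C5 and C8 are para-related oxygenated carbons with the oxygenated pair C6/C7 between them. This is a hydroquinone whose four C–O carbons map onto the four carbons of a squaric ester, while C4a and C8a are simply the C=C bond of a monocyclic 4-pyranone in which C8a carries only hydrogen. Ring A can therefore be grown onto a finished ring C by ring expansion of a cyclobutenone, with all four oxygens delivered already differentiated.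

## Retrosynthesis

**19 to 17.** The three benzyl C–O bonds of 18 (O7, O3', O4') are cut first, so that one neutral hydrogenolysis releases 19 at the very end. Benzyl is preferred to acetal or silyl groups because it survives the enolate, Grignard and thermal steps. The O8–CH3 bond of 18 is cut next, giving hydroquinone 17; the forward methylation only has to distinguish the free 8-OH from the chelated 5-OH.

**17 to 14 (key disconnection).** The C8–C8a bond is cut and ring A is contracted to a four-membered ring, giving 4-hydroxycyclobutenone 14 through cyclohexadienone 16 and dienylketene 15. This is preferred to any cut that keeps a benzene ring A, because 14 contains no hexasubstituted arene: its four oxygenated carbons come from a squarate and the other two are the pyranone C=C. The forward reaction must open the cyclobutenone with the hydroxyl turning outward and must close onto the one available pyranone C–H carbon.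

**14 to 12 and 11.** The ketone of 14 is masked as the dimethyl ketal 13, and the bond between the carbinol carbon and the pyranone carbon is cut to give alkenylmagnesium species 12 and ketal 11. The ketal leaves a single carbonyl for the nucleophile, so the carbinol carbon is fixed next to the methoxy-bearing carbon. Because the ring is four-membered, the benzyloxy carbon is then opposite the carbinol whichever end of the intermediate cation water attacks during deketalisation.

**11 to 9.** The benzyl C–O bond of 11 is traced to an alkoxide exchange on tetramethoxy ketal 10. Exchange can occur only at the vinylogous ester carbon, which is the carbon 1,3 to the free carbonyl. Ketal 10 comes in one step from dimethyl squarate 9.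

**12 to 7.** The C–Mg bond of 12 is traced to the C–I bond of iodopyranone 8, and that to the C5–H bond of pyranone 7. Going through the iodide places the metal unambiguously at the carbon next to the carbonyl and remote from the aryl group.

**7 to 4 and 5.** Ring C is opened at the ring oxygen–CH bond to give enol ether diketone 6. Cutting the bond between the aroyl carbon and the methylene of 6 gives acid chloride 4 and (E)-4-methoxybut-3-en-2-one 5. The forward sequence is an enolate acylation followed by acid-catalysed closure with loss of methanol.

**4 to 1.** Acid chloride 4 derives from acid 3, obtained by saponification of the fully benzylated ester 2, which comes from 3,4-dihydroxy-5-methoxybenzoic acid 1. Ring B thus arrives with its 5'-OMe in place and its catechol masked.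

## Roads not taken

**Alternative 1:** Ring C is cut at C2–C3 and C3–C4, with C3 supplied as a one-carbon phosphorus ylide.
- Forward step: the silyl ester A1 of an O-aroylated salicylic acid is acylated at the silyl ester carbonyl by a silylated methylenephosphorane. The resulting acyl ylide olefinates the neighbouring aryl ester carbonyl in an intramolecular Wittig reaction, giving flavone A2.
- Merits: it is convergent from two benzoic acids, runs under neutral conditions and has direct precedent for flavones. A2 needs only one hydrogenolysis to reach 19, with no selective methylation and no air-sensitive hydroquinone. In the end game it is better than the chosen plan.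
- Weak points: A1 already contains the hexasubstituted ring A, a salicylate with four further oxygens in fixed benzyl/methyl alternation. Its regiocontrolled preparation is the hard part of the molecule and would need more steps than the whole squarate branch. The carbonyl to be acylated is flanked by two ortho substituents and the ester to be olefinated sits on a doubly ortho-substituted phenol, so both stages are hindered.
- Comparison: the chosen plan sets against the cleaner end game a ring A built in two operations from 9, with its oxygens differentiated before the ring exists.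

**Alternative 2:** Ring C is cut at O1–C8a.
- Forward step: diaryl 1,3-diketone A3 is oxidised at a graphite anode in a fluorinated alcohol with a quaternary ammonium electrolyte. The enol oxygen is joined to the ring A C–H carbon to give flavone A4.
- Merits: the ring A partner needs one substituent fewer (a C–H in place of a phenol), A3 comes from a plain Claisen condensation, and no stoichiometric oxidant or organometallic step is needed. If the arene were in hand the route could be shorter than the chosen one.
- Weak points: the anode oxidises the very electron-rich tetraalkoxy ring to a radical cation. The tethered enol oxygen can reach two ortho carbons, the C–H carbon and the benzyloxy-bearing one, so ipso attack with loss of benzyl competes. Benzylic oxidation of the ethers and over-oxidation of the para-dialkoxy unit to a quinone are further plausible pathways. Ring B must carry acetates to lower its oxidation potential, which adds a separate base deprotection of a sensitive catechol. The pentasubstituted ring A ketone still has to be prepared with the correct benzyl/methyl alternation.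
- Comparison: the chosen plan relies on a pericyclic step with one possible closure site and a well-established reaction class, and takes ring A from a symmetric four-carbon unit.

**Alternative 3:** Ring A is cut at C4a–C5 in a biomimetic fold.
- Forward step: excess lithium amide base converts pyranone keto ester A5 into a vinylogous enolate that attacks the terminal ester through the pyranone carbon. Loss of methanol and enolisation give flavone A6.
- Merits: the 5,7-dihydroxy-6,8-dimethoxy pattern arises directly, hydroxyls from carbonyls and methoxyls from the chain. No hydroxyl differentiation is needed and only two benzyl ethers remain to be removed. This is the shortest end game of all four plans.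
- Weak points: A5 is an alpha,alpha'-dimethoxy beta-keto ester chain on a pyranone, with several acidic sites and two epimerisable centres. It is hard to assemble and prone to retro-Claisen cleavage and elimination of methoxide. The closure must occur through the weakly nucleophilic pyranone carbon in preference to O-acylation to a lactone. Such folds are known for simple resorcinol products, not for alternately O-methylated ones.
- Comparison: the chosen plan has a precursor assembled from two simple blocks by one Grignard addition, and a key step whose regiochemistry is fixed by constitution.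

Key step: step 10

Assumption: 13, 14 and the transient 16 each hold one stereocentre and are used as racemates, since that carbon becomes aromatic in step 10; 19 is achiral.

## Route

Step 1
Reactants: 1 3,4-dihydroxy-5-methoxybenzoic acid
Product: 2 benzyl 3,4-bis(benzyloxy)-5-methoxybenzoate
Conditions: BnBr (3.5 equiv), K2CO3, DMF, 60 °C
Reagents that add atoms: benzyl bromide, BrCc1ccccc1
Why: Williamson alkylation of both phenols and the carboxylate in one pot; exhaustive benzylation avoids any selectivity question.

Step 2
Reactants: 2 benzyl 3,4-bis(benzyloxy)-5-methoxybenzoate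
Product: 3 3,4-bis(benzyloxy)-5-methoxybenzoic acid
Conditions: NaOH, THF/MeOH/H2O, 60 °C; then HCl (aq.)
Reagents that add atoms: sodium hydroxide, [Na+].[OH-]
Why: Saponification of the benzyl ester; aryl benzyl ethers and the aryl methyl ether are inert to hydroxide.

Step 3
Reactants: 3 3,4-bis(benzyloxy)-5-methoxybenzoic acid
Product: 4 3,4-bis(benzyloxy)-5-methoxybenzoyl chloride
Conditions: (COCl)2, DMF (cat.), CH2Cl2, 0 °C to rt
Reagents that add atoms: oxalyl chloride, ClC(=O)C(Cl)=O
Why: Acid chloride formation through the Vilsmeier-type chloroiminium species; the by-products are gases and the chloride is used crude.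

Step 4
Reactants: 4 3,4-bis(benzyloxy)-5-methoxybenzoyl chloride; 5 (E)-4-methoxybut-3-en-2-one
Product: 7 2-[3,4-bis(benzyloxy)-5-methoxyphenyl]-4H-pyran-4-one, via methoxypentenedione 6 (not isolated)
Conditions: 5 (2 equiv), LiN(SiMe3)2 (2 equiv), THF, −78 °C, then 4; crude 6: CF3CO2H (cat.), toluene, rt
Reagents that add atoms: none
Why: Claisen-type C-acylation of the kinetic methyl ketone enolate (the second equivalent absorbs the acidic diketone proton) gives 6. Acid then lets the enol oxygen add to the beta-methoxy enone and expel methanol, an established 4-pyranone synthesis from acid chlorides.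

Step 5
Reactants: 7 2-[3,4-bis(benzyloxy)-5-methoxyphenyl]-4H-pyran-4-one
Product: 8 2-[3,4-bis(benzyloxy)-5-methoxyphenyl]-5-iodo-4H-pyran-4-one
Conditions: I2, pyridine, CH2Cl2, rt, dark
Reagents that add atoms: iodine, II
Why: Amine-mediated alpha-iodination of an enone: pyridine adds reversibly to the unsubstituted C6, the enolate is iodinated at C5 and pyridine is expelled. The aryl-bearing C2 is not attacked, so C3 stays free, and iodine without an activator should spare the alkoxylated ring B.

Step 6
Reactants: 9 dimethyl squarate (3,4-dimethoxycyclobut-3-ene-1,2-dione)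
Product: 10 2,3,4,4-tetramethoxycyclobut-2-en-1-one
Conditions: MeOSiMe3 (2.5 equiv), Me3SiOTf (cat.), CH2Cl2, −78 °C to rt
Reagents that add atoms: methoxytrimethylsilane, CO[Si](C)(C)C
Why: Silyl-triflate-catalysed ketalisation with an alkoxysilane (Noyori conditions); after one carbonyl is ketalised the other is a vinylogous ester and too electron-rich to react, so the monoketal should result. Using methoxy throughout makes any alkoxy scrambling invisible.

Step 7
Reactants: 10 2,3,4,4-tetramethoxycyclobut-2-en-1-one
Product: 11 3-(benzyloxy)-2,4,4-trimethoxycyclobut-2-en-1-one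
Conditions: BnOH (excess), NaH (cat.), THF, 0 °C to rt, MeOH removed under reduced pressure
Reagents that add atoms: benzyl alcohol, OCc1ccccc1
Why: Alkoxide addition–elimination at C3, the beta-carbon of the vinylogous ester and the only electrophilic sp2 carbon bearing a leaving group. The alpha-methoxy enol ether and the ketal are inert to alkoxide, and the equilibrium is driven by excess alcohol and removal of methanol.

Step 8
Reactants: 8 2-[3,4-bis(benzyloxy)-5-methoxyphenyl]-5-iodo-4H-pyran-4-one; 11 3-(benzyloxy)-2,4,4-trimethoxycyclobut-2-en-1-one
Product: 13 2-[3,4-bis(benzyloxy)-5-methoxyphenyl]-5-[3-(benzyloxy)-1-hydroxy-2,4,4-trimethoxycyclobut-2-en-1-yl]-4H-pyran-4-one (racemic), via pyranonylmagnesium chloride 12 (not isolated)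
Conditions: 8, iPrMgCl·LiCl, THF, −40 °C; then 11, LaCl3·2LiCl, −40 to 0 °C; aq. NH4Cl
Reagents that add atoms: none
Why: Iodine–magnesium exchange on an alpha-iodo vinylogous ester is fast at low temperature and gives an alkenyl Grignard reagent that tolerates its own deactivated carbonyl. Lanthanum-assisted 1,2-addition to the only carbonyl of 11 gives the tertiary alcohol; the new stereocentre is uncontrolled and is destroyed in step 10.

Step 9
Reactants: 13 2-[3,4-bis(benzyloxy)-5-methoxyphenyl]-5-[3-(benzyloxy)-1-hydroxy-2,4,4-trimethoxycyclobut-2-en-1-yl]-4H-pyran-4-one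
Product: 14 2-(benzyloxy)-4-{6-[3,4-bis(benzyloxy)-5-methoxyphenyl]-4-oxo-4H-pyran-3-yl}-4-hydroxy-3-methoxycyclobut-2-en-1-one (racemic)
Conditions: oxalic acid (aq.) on SiO2, CH2Cl2, 0 °C to rt
Reagents that add atoms: water, O
Why: Mild hydrolysis of a vinylogous ortho ester: the ketal carbon should ionise to a 1,3-dialkoxycyclobutenyl cation far more readily than the carbinol ionises. Water attack at either end of that cation gives the same constitution, with the benzyloxy carbon opposite the carbinol.

Step 10
Reactants: 14 2-(benzyloxy)-4-{6-[3,4-bis(benzyloxy)-5-methoxyphenyl]-4-oxo-4H-pyran-3-yl}-4-hydroxy-3-methoxycyclobut-2-en-1-one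
Product: 17 7-(benzyloxy)-2-[3,4-bis(benzyloxy)-5-methoxyphenyl]-5,8-dihydroxy-6-methoxy-4H-chromen-4-one, via dienylketene 15 (not isolated), via cyclohexadienone 16 (not isolated)
Conditions: p-xylene (degassed), 138 °C, Ar
Reagents that add atoms: none
Why: Heating opens the cyclobutenone by conrotatory 4π electrocyclic cleavage of the bond between the carbonyl carbon and the carbinol carbon; the hydroxyl donor rotates outward, so the pyranonyl group turns inward and lies cis to the ketene in 15. The ketene C=C, the central enol ether C=C and the adjacent pyranone C=C then form a hexatriene that closes by 6π electrocyclisation, the ketene carbon bonding to the pyranone C–H carbon; this forms the C8–C8a bond and the six-membered carbocycle of 16. Enolisation of the C8 ketone with loss of the C8a hydrogen aromatises ring A and gives hydroquinone 17. This is the Moore rearrangement, whose closest known cases are 4-aryl-, 4-heteroaryl- and 4-alkenyl-4-hydroxycyclobutenones, including benzannulation onto the C=C bond of chromone-type heterocycles. No stereocentre remains, because the carbinol centre of 14 and the C8a centre of 16 both become aromatic carbons. The step needs outward rotation of the hydroxyl, which its donor character secures, and a single closure site, which the substrate secures because the pyranone carbon that bears the four-membered ring has only one sp2 C–H neighbour, the other being the carbonyl carbon. The oxygen pattern is fixed by constitution: carbinol carbon to C5, methoxy carbon to C6, benzyloxy carbon to C7, carbonyl carbon to C8. Degassed solvent and argon protect the air-sensitive hydroquinone, which is carried on at once.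

Step 11
Reactants: 17 7-(benzyloxy)-2-[3,4-bis(benzyloxy)-5-methoxyphenyl]-5,8-dihydroxy-6-methoxy-4H-chromen-4-one
Product: 18 7-(benzyloxy)-2-[3,4-bis(benzyloxy)-5-methoxyphenyl]-5-hydroxy-6,8-dimethoxy-4H-chromen-4-one
Conditions: MeI (1.1 equiv), K2CO3 (1.2 equiv), acetone (degassed), rt, Ar
Reagents that add atoms: iodomethane, CI
Why: Williamson methylation; the 5-OH is tied in a six-membered hydrogen bond to the C4 carbonyl and is the less acidic and less nucleophilic phenol, so one equivalent of iodomethane should react only at O8, as in the standard partial methylation of 5-hydroxyflavones.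

Step 12
Reactants: 18 7-(benzyloxy)-2-[3,4-bis(benzyloxy)-5-methoxyphenyl]-5-hydroxy-6,8-dimethoxy-4H-chromen-4-one
Product: 19 2-(3,4-dihydroxy-5-methoxyphenyl)-5,7-dihydroxy-6,8-dimethoxy-4H-chromen-4-one (5,7,3',4'-tetrahydroxy-6,8,5'-trimethoxyflavone)
Conditions: H2 (1 atm), Pd/C, THF/MeOH, rt
Reagents that add atoms: none
Why: Hydrogenolysis of three aryl benzyl ethers; the flavone C2–C3 double bond, part of a vinylogous ester, and the aryl methyl ethers should not be reduced at balloon pressure. The catechol is released last under neutral conditions.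

## Compound list

1 | 3,4-dihydroxy-5-methoxybenzoic acid | COc1cc(C(=O)O)cc(O)c1O | starting material
2 | benzyl 3,4-bis(benzyloxy)-5-methoxybenzoate | COc1cc(C(=O)OCc2ccccc2)cc(OCc2ccccc2)c1OCc1ccccc1 | intermediate
3 | 3,4-bis(benzyloxy)-5-methoxybenzoic acid | COc1cc(C(=O)O)cc(OCc2ccccc2)c1OCc1ccccc1 | intermediate
4 | 3,4-bis(benzyloxy)-5-methoxybenzoyl chloride | COc1cc(C(=O)Cl)cc(OCc2ccccc2)c1OCc1ccccc1 | intermediate
5 | (E)-4-methoxybut-3-en-2-one | CO/C=C/C(C)=O | starting material
6 | (E)-1-[3,4-bis(benzyloxy)-5-methoxyphenyl]-5-methoxypent-4-ene-1,3-dione | CO/C=C/C(=O)CC(=O)c1cc(OC)c(OCc2ccccc2)c(OCc2ccccc2)c1 | intermediate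
7 | 2-[3,4-bis(benzyloxy)-5-methoxyphenyl]-4H-pyran-4-one | COc1cc(-c2cc(=O)cco2)cc(OCc2ccccc2)c1OCc1ccccc1 | intermediate
8 | 2-[3,4-bis(benzyloxy)-5-methoxyphenyl]-5-iodo-4H-pyran-4-one | COc1cc(-c2cc(=O)c(I)co2)cc(OCc2ccccc2)c1OCc1ccccc1 | intermediate
9 | dimethyl squarate (3,4-dimethoxycyclobut-3-ene-1,2-dione) | COC1=C(OC)C(=O)C1=O | starting material
10 | 2,3,4,4-tetramethoxycyclobut-2-en-1-one | COC1=C(OC)C(OC)(OC)C1=O | intermediate
11 | 3-(benzyloxy)-2,4,4-trimethoxycyclobut-2-en-1-one | COC1=C(OCc2ccccc2)C(OC)(OC)C1=O | intermediate
12 | {6-[3,4-bis(benzyloxy)-5-methoxyphenyl]-4-oxo-4H-pyran-3-yl}magnesium chloride (as its LiCl complex) | COc1cc(-c2cc(=O)c([Mg]Cl)co2)cc(OCc2ccccc2)c1OCc1ccccc1 | intermediate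
13 | 2-[3,4-bis(benzyloxy)-5-methoxyphenyl]-5-[3-(benzyloxy)-1-hydroxy-2,4,4-trimethoxycyclobut-2-en-1-yl]-4H-pyran-4-one (racemic) | COC1=C(OCc2ccccc2)C(OC)(OC)C1(O)c1coc(-c2cc(OC)c(OCc3ccccc3)c(OCc3ccccc3)c2)cc1=O | intermediate
14 | 2-(benzyloxy)-4-{6-[3,4-bis(benzyloxy)-5-methoxyphenyl]-4-oxo-4H-pyran-3-yl}-4-hydroxy-3-methoxycyclobut-2-en-1-one (racemic) | O=C1C(OCc2ccccc2)=C(OC)C1(O)c1coc(-c2cc(OC)c(OCc3ccccc3)c(OCc3ccccc3)c2)cc1=O | intermediate
15 | (3Z)-2-(benzyloxy)-4-{6-[3,4-bis(benzyloxy)-5-methoxyphenyl]-4-oxo-4H-pyran-3-yl}-4-hydroxy-3-methoxybuta-1,3-dien-1-one | O=C=C(OCc1ccccc1)/C(OC)=C(/O)c1coc(-c2cc(OC)c(OCc3ccccc3)c(OCc3ccccc3)c2)cc1=O | intermediate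
16 | 7-(benzyloxy)-2-[3,4-bis(benzyloxy)-5-methoxyphenyl]-5-hydroxy-6-methoxy-4H-chromene-4,8(8aH)-dione (racemic) | O=C1C(OCc2ccccc2)=C(OC)C(O)=C2C(=O)C=C(c3cc(OC)c(OCc4ccccc4)c(OCc4ccccc4)c3)OC12 | intermediate
17 | 7-(benzyloxy)-2-[3,4-bis(benzyloxy)-5-methoxyphenyl]-5,8-dihydroxy-6-methoxy-4H-chromen-4-one | COc1cc(-c2cc(=O)c3c(O)c(OC)c(OCc4ccccc4)c(O)c3o2)cc(OCc2ccccc2)c1OCc1ccccc1 | intermediate
18 | 7-(benzyloxy)-2-[3,4-bis(benzyloxy)-5-methoxyphenyl]-5-hydroxy-6,8-dimethoxy-4H-chromen-4-one | COc1cc(-c2cc(=O)c3c(O)c(OC)c(OCc4ccccc4)c(OC)c3o2)cc(OCc2ccccc2)c1OCc1ccccc1 | intermediate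
19 | 2-(3,4-dihydroxy-5-methoxyphenyl)-5,7-dihydroxy-6,8-dimethoxy-4H-chromen-4-one | COc1cc(-c2cc(=O)c3c(O)c(OC)c(O)c(OC)c3o2)cc(O)c1O | target

## Step count and least certain steps

Total step count: 12. Longest linear sequence: 10 steps (steps 1 to 5 and 8 to 12); the squarate branch (steps 6 and 7) joins at step 8.

**Step 10 (key step).** The most likely failure is diversion of ketene 15 before it closes. Any ring opening with the hydroxyl turned inward lets the hydroxyl add to the ketene and form a butenolide. Closure onto the electron-poor pyranone C=C may also be slower than onto a simple arene, leaving time for ketene dimerisation. The hydroquinone may oxidise to the quinone during isolation. The fallback sets out from 14 and caps the carbinol with Et3SiOTf and 2,6-lutidine to give 2-(benzyloxy)-4-{6-[3,4-bis(benzyloxy)-5-methoxyphenyl]-4-oxo-4H-pyran-3-yl}-3-methoxy-4-[(triethylsilyl)oxy]cyclobut-2-en-1-one F1. This cannot lactonise and still opens with the oxygen outward. Thermolysis should give the air-stable, monoprotected 7-(benzyloxy)-2-[3,4-bis(benzyloxy)-5-methoxyphenyl]-8-hydroxy-6-methoxy-5-[(triethylsilyl)oxy]-4H-chromen-4-one F2. Its single free phenol is methylated (MeI, K2CO3) to 7-(benzyloxy)-2-[3,4-bis(benzyloxy)-5-methoxyphenyl]-6,8-dimethoxy-5-[(triethylsilyl)oxy]-4H-chromen-4-one F3, and Bu4NF removes the silyl group, returning to the route at 18.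

**Step 7.** The exchange is reversible, so conversion may stall and leave mixtures of 10 and 11 that are hard to separate; alkoxide may also attack the carbonyl and degrade the ring. The fallback replaces the equilibrium by two irreversible operations. From 10, LiOH in THF/H2O displaces the vinylogous methoxy group to give 3-hydroxy-2,4,4-trimethoxycyclobut-2-en-1-one F4, kept as its lithium salt so that the ketal is never exposed to acid. Its two oxygens are equivalent by symmetry of the four-membered ring, so O-benzylation (BnBr, DMF) can give only one benzyl ether and returns to the route at 11.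

**Step 8.** The stabilised and hindered alkenylmagnesium species 12 may add too slowly to the donor-substituted, neopentyl-like carbonyl of 11. On warming, 12 would then decompose, or residual isopropyl Grignard reagent would attack the pyranone. The fallback offers 12 a much more electrophilic dione. From 9, exchange of one methoxy group with one equivalent of benzyl alcohol gives 3-(benzyloxy)-4-methoxycyclobut-3-ene-1,2-dione F5 after chromatography. Grignard addition to squaric esters is standard but here cannot distinguish the two carbonyls. Attack next to the methoxy-bearing carbon gives 14 itself; attack at the other carbonyl gives the regioisomer 3-(benzyloxy)-4-{6-[3,4-bis(benzyloxy)-5-methoxyphenyl]-4-oxo-4H-pyran-3-yl}-4-hydroxy-2-methoxycyclobut-2-en-1-one F6, which is removed by chromatography. The fallback returns to the route at 14, bypassing 11, 13 and step 9 at the cost of the material lost as the regioisomer.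

**Step 9.** Acid may ionise the tertiary carbinol in competition with the ketal. The carbinol is allylic to the benzyloxy enol ether and sits on the donor position of the pyranone, so it is doubly activated; its ionisation would end in loss of benzyl alcohol and a rearranged enone. The fallback removes that leaving group before hydrolysis. From 13, N-(trimethylsilyl)imidazole gives 2-[3,4-bis(benzyloxy)-5-methoxyphenyl]-5-{3-(benzyloxy)-2,4,4-trimethoxy-1-[(trimethylsilyl)oxy]cyclobut-2-en-1-yl}-4H-pyran-4-one F7. Wet silica with oxalic acid then cleaves only the vinylogous ortho ester to give 2-(benzyloxy)-4-{6-[3,4-bis(benzyloxy)-5-methoxyphenyl]-4-oxo-4H-pyran-3-yl}-3-methoxy-4-[(trimethylsilyl)oxy]cyclobut-2-en-1-one F8, in which the adjacent carbonyl now deactivates the carbinol carbon. Et3N·3HF removes the silyl group and returns to the route at 14.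

**Step 5.** Iodination may take an electrophilic course instead of the amine-mediated one. Iodine would then enter at C3 next to the aryl group or on the alkoxylated ring B, giving regioisomers that are hard to separate. The fallback places the halogen before the ring exists. From 5, bromination and dehydrobromination (Br2, then Et3N) give (Z)-3-bromo-4-methoxybut-3-en-2-one F8a, listed below as F9. Its kinetic lithium enolate is acylated by 4 as in step 4 to give (Z)-1-[3,4-bis(benzyloxy)-5-methoxyphenyl]-4-bromo-5-methoxypent-4-ene-1,3-dione F10. Acid closes this to 2-[3,4-bis(benzyloxy)-5-methoxyphenyl]-5-bromo-4H-pyran-4-one F11, in which the halogen can only be at C5. A copper-catalysed halide exchange (CuI, NaI, N,N'-dimethylethylenediamine, dioxane, 110 °C; aromatic Finkelstein reaction) returns to the route at 8. For clarity, the bromo enone (Z)-3-bromo-4-methoxybut-3-en-2-one F9 is the first compound of this fallback.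

## Further compounds

F1 | step 10 | 2-(benzyloxy)-4-{6-[3,4-bis(benzyloxy)-5-methoxyphenyl]-4-oxo-4H-pyran-3-yl}-3-methoxy-4-[(triethylsilyl)oxy]cyclobut-2-en-1-one (racemic) | CC[Si](CC)(CC)OC1(c2coc(-c3cc(OC)c(OCc4ccccc4)c(OCc4ccccc4)c3)cc2=O)C(OC)=C(OCc2ccccc2)C1=O
F2 | step 10 | 7-(benzyloxy)-2-[3,4-bis(benzyloxy)-5-methoxyphenyl]-8-hydroxy-6-methoxy-5-[(triethylsilyl)oxy]-4H-chromen-4-one | CC[Si](CC)(CC)Oc1c(OC)c(OCc2ccccc2)c(O)c2oc(-c3cc(OC)c(OCc4ccccc4)c(OCc4ccccc4)c3)cc(=O)c12
F3 | step 10 | 7-(benzyloxy)-2-[3,4-bis(benzyloxy)-5-methoxyphenyl]-6,8-dimethoxy-5-[(triethylsilyl)oxy]-4H-chromen-4-one | CC[Si](CC)(CC)Oc1c(OC)c(OCc2ccccc2)c(OC)c2oc(-c3cc(OC)c(OCc4ccccc4)c(OCc4ccccc4)c3)cc(=O)c12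
F4 | step 7 | 3-hydroxy-2,4,4-trimethoxycyclobut-2-en-1-one (handled as its lithium salt) | COC1=C(O)C(OC)(OC)C1=O
F5 | step 8 | 3-(benzyloxy)-4-methoxycyclobut-3-ene-1,2-dione | COC1=C(OCc2ccccc2)C(=O)C1=O
F6 | step 8 | 3-(benzyloxy)-4-{6-[3,4-bis(benzyloxy)-5-methoxyphenyl]-4-oxo-4H-pyran-3-yl}-4-hydroxy-2-methoxycyclobut-2-en-1-one (racemic) | O=C1C(OC)=C(OCc2ccccc2)C1(O)c1coc(-c2cc(OC)c(OCc3ccccc3)c(OCc3ccccc3)c2)cc1=O
F7 | step 9 | 2-[3,4-bis(benzyloxy)-5-methoxyphenyl]-5-{3-(benzyloxy)-2,4,4-trimethoxy-1-[(trimethylsilyl)oxy]cyclobut-2-en-1-yl}-4H-pyran-4-one (racemic) | COC1=C(OCc2ccccc2)C(OC)(OC)C1(O[Si](C)(C)C)c1coc(-c2cc(OC)c(OCc3ccccc3)c(OCc3ccccc3)c2)cc1=O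
F8 | step 9 | 2-(benzyloxy)-4-{6-[3,4-bis(benzyloxy)-5-methoxyphenyl]-4-oxo-4H-pyran-3-yl}-3-methoxy-4-[(trimethylsilyl)oxy]cyclobut-2-en-1-one (racemic) | O=C1C(OCc2ccccc2)=C(OC)C1(O[Si](C)(C)C)c1coc(-c2cc(OC)c(OCc3ccccc3)c(OCc3ccccc3)c2)cc1=O
F9 | step 5 | (Z)-3-bromo-4-methoxybut-3-en-2-one | CO/C=C(\Br)C(C)=O
F10 | step 5 | (Z)-1-[3,4-bis(benzyloxy)-5-methoxyphenyl]-4-bromo-5-methoxypent-4-ene-1,3-dione | CO/C=C(\Br)C(=O)CC(=O)c1cc(OC)c(OCc2ccccc2)c(OCc2ccccc2)c1
F11 | step 5 | 2-[3,4-bis(benzyloxy)-5-methoxyphenyl]-5-bromo-4H-pyran-4-one | COc1cc(-c2cc(=O)c(Br)co2)cc(OCc2ccccc2)c1OCc1ccccc1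
A1 | alternative 1 | tert-butyldimethylsilyl 2,4-bis(benzyloxy)-6-{[3,4-bis(benzyloxy)-5-methoxybenzoyl]oxy}-3,5-dimethoxybenzoate | CC(C)(C)[Si](C)(C)OC(=O)c1c(OCc2ccccc2)c(OC)c(OCc2ccccc2)c(OC)c1OC(=O)c1cc(OC)c(OCc2ccccc2)c(OCc2ccccc2)c1
A2 | alternative 1 | 5,7-bis(benzyloxy)-2-[3,4-bis(benzyloxy)-5-methoxyphenyl]-6,8-dimethoxy-4H-chromen-4-one | COc1cc(-c2cc(=O)c3c(OCc4ccccc4)c(OC)c(OCc4ccccc4)c(OC)c3o2)cc(OCc2ccccc2)c1OCc1ccccc1
A3 | alternative 2 | 5-{3-[2,4-bis(benzyloxy)-3,5-dimethoxyphenyl]-3-oxopropanoyl}-3-methoxy-1,2-phenylene diacetate | COc1cc(C(=O)CC(=O)c2cc(OC)c(OCc3ccccc3)c(OC)c2OCc2ccccc2)cc(OC(C)=O)c1OC(C)=O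
A4 | alternative 2 | 5-[5,7-bis(benzyloxy)-6,8-dimethoxy-4-oxo-4H-chromen-2-yl]-3-methoxy-1,2-phenylene diacetate | COc1cc(-c2cc(=O)c3c(OCc4ccccc4)c(OC)c(OCc4ccccc4)c(OC)c3o2)cc(OC(C)=O)c1OC(C)=O
A5 | alternative 3 | methyl 4-{6-[3,4-bis(benzyloxy)-5-methoxyphenyl]-4-oxo-4H-pyran-2-yl}-2,4-dimethoxy-3-oxobutanoate (mixture of stereoisomers) | COC(=O)C(OC)C(=O)C(OC)c1cc(=O)cc(-c2cc(OC)c(OCc3ccccc3)c(OCc3ccccc3)c2)o1
A6 | alternative 3 | 2-[3,4-bis(benzyloxy)-5-methoxyphenyl]-5,7-dihydroxy-6,8-dimethoxy-4H-chromen-4-one | COc1cc(-c2cc(=O)c3c(O)c(OC)c(O)c(OC)c3o2)cc(OCc2ccccc2)c1OCc1ccccc1
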